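At late times the target in these flasks is what the free enzyme converted while it stayed folded, less what has since gone on to over-reaction product, so we reckon how much conversion one charge of enzyme can deliver.

    free enzyme → unfolded enzyme (k1 = 5.96 × 10⁻⁴ h⁻¹, Ea1 = 219 kJ mol⁻¹)
    starting material + free enzyme → target + free enzyme, rate k2*[starting material]^3*[free enzyme]/(1 + ([starting material]/Kh2)^3) (Kh2 = 4.95 mM, k2 = 2.15 × 10⁶ M⁻³ s⁻¹, Ea2 = 15.0 kJ mol⁻¹)
    target → over-reaction product (k3 = 8.92 × 10⁻⁵ h⁻¹, Ea3 = 100 kJ mol⁻¹)
    (constants at 5 °C)

| flask | starting material | free enzyme | temperature | time |
|---|---|---|---|---|
| eta | 0.011 M | 2.2 µM | 45 °C | 20 h |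
| gamma | 0.011 M | 2.2 µM | 5 °C | 20 h |
| zeta | 0.011 M | 2.2 µM | 25 °C | 20 h |

- at 5 °C the constants are as listed, elsewhere as the activation energies make them

1. which flask leads in amount of target, in percent of the starting material charged ("all alike" within 1.5 percentage points) (eta / gamma / zeta / all alike)
2. how much target is there at the end, in percent of the starting material charged: eta
3. how much target is there at the end, in percent of the starting material charged: gamma
4. how much target is there at the end, in percent of the starting material charged: zeta

Unfolding is first order, so the time integral of [free enzyme] over the run is closed: the charge, times one minus the exponential of minus the unfolding constant times the time, over that constant. Dividing the catalytic rate by [free enzyme] then separates the variables. With a the fraction of [starting material] left and b the cube of Kh over the charge, 0.0911, the integrated rate law reads 1 − a + (b/2)(1/a^2 − 1) = w. Here w is the catalytic dose, the zero-order ceiling rate (the catalytic constant times the cube of Kh times [free enzyme]) taken over that integral and told as a share of the charge, a measure and not a yield; for gamma it is 373%.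

Warming raises the unfolding constant from 5.96 × 10⁻⁴ h⁻¹ to 0.342 h⁻¹ in zeta and 88.3 h⁻¹ in eta. The doses therefore fall to 84.7% and 0.481%, because unfolding speeds up by 1.5 × 10⁵ from the coldest flask to the hottest while the catalytic step gains 2.3.

We solve the law where each flask ends. Eta stays near a = one, where the left side climbs with slope one plus b. Gamma's dose is above one charge, so we drop a beside one. Zeta ends near a = Kh over the charge, 45.0%, where the slope is 2, so we take one Newton step from there. Each yield then takes, as if the target had stood from the start, the over-reaction survival of the whole run, 66.4% in eta, 99.8% in gamma and 96.8% in zeta. We get 0.292% for eta, 87.0% for gamma and 59.0% for zeta, so gamma leads.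

The forecast named gamma, with 0.29% for eta, 87.4% for gamma and 58.6% for zeta, a little apart from ours on gamma and zeta, on the ground that “The enzyme's unfolding has a far higher activation energy than the catalytic step”.

The simulation puts gamma first, with 0.292% in eta, 87.3% in gamma and 58.6% in zeta.

A flask like eta kept at 20 °C takes the same reckoning. Its unfolding constant of 0.0758 h⁻¹ gives a dose of 269%, less than gamma's 373% but still more than one full charge. The gamma branch of the law then leaves 16.2% of the starting material, and survival brings the target to 82.5%. The simulated flask ends with 15.5% starting material, 22.0% of its free enzyme and 83.3% target.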